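**Retrosynthetic overview**

1. Target ⇒ C15 desilylation, C8 esterification with (Z)-4-acetoxy-3-methylbut-2-enoic acid (from 4-methylfuran-2(5H)-one), α-methylenation and lactonisation of a C7 acetate on a 1,10-epoxycyclodeca-2,4-dien-6-one.
2. Epoxide ⇒ reagent-controlled epoxidation of the 1(10)E alkene of a (1(10)E,2Z,4Z)-cyclodecatrien-6-one.
3. Ten-membered ring ⇒ cleavage of the C6–C10 bond of a trans-fused bicyclo[5.3.0]decadiene by a palladium-triggered, alkoxide-driven Grob-type fragmentation that creates the C6 ketone and the E C1=C10 alkene.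
4. Bicycle ⇒ ring-closing metathesis (C2=C3) of a cyclopentanol carrying a vinyl carbinol carbonate on C10 and a dienyl group on C6; these come from a reductive aldol of a 2-methyl-4-silyloxycyclopentenone with acrolein and from vinylcopper carbocupration of a propargyl silyl ether.
5. Ring order: cyclopentane (bought, carries C8) → cycloheptadiene → cyclodecatrienone → oxirane → γ-lactone.

Assumption: silyl ethers 1 and 8 are bought as such (protecting groups not counted in their size); target carbons are labelled C1–C15 as in germacranolides (C12 lactone carbonyl on O6, C13 exocyclic methylene, C14 methyl on C10, C15 on C4, ester on O8) and these labels are used for all intermediates.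

**Route**

Step 1
Reactants: 1 (S)-4-[(tert-butyldimethylsilyl)oxy]cyclopent-2-en-1-one
Product: 2 (S)-4-[(tert-butyldimethylsilyl)oxy]-2-iodocyclopent-2-en-1-one
Conditions: I2, pyridine/CH2Cl2 (1:1), 0 °C → rt
Reagents that add atoms: iodine (II)
Why: α-Iodination of the enone by pyridine conjugate addition, iodination and elimination (Baylis–Hillman-type mechanism) leaves the C8 stereocentre untouched.

Step 2
Reactants: 2 (S)-4-[(tert-butyldimethylsilyl)oxy]-2-iodocyclopent-2-en-1-one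
Product: 3 (S)-4-[(tert-butyldimethylsilyl)oxy]-2-methylcyclopent-2-en-1-one
Conditions: SnMe4, Pd2(dba)3 (2.5 mol %), AsPh3 (10 mol %), CuI (copper iodide, 10 mol %), NMP, 60 °C
Reagents that add atoms: tetramethylstannane (C[Sn](C)(C)C)
Why: Stille cross-coupling of the α-iodoenone under neutral conditions transfers the C14 methyl without β-elimination of the silyloxy group.

Step 3
Reactants: 3 (S)-4-[(tert-butyldimethylsilyl)oxy]-2-methylcyclopent-2-en-1-one; 4 acrolein
Product: 7 tert-butyl (1S)-1-[(1S,4R)-4-{[tert-butyl(dimethyl)silyl]oxy}-1-methyl-2-oxocyclopentyl]prop-2-en-1-yl carbonate, via lithium enolate 5 (not isolated), via lithium aldolate 6 (not isolated)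
Conditions: LiBH(s-Bu)3, THF, −78 °C; 4, −78 °C; Boc2O, −78 → 0 °C
Reagents that add atoms: di-tert-butyl dicarbonate (CC(C)(C)OC(=O)OC(=O)OC(C)(C)C)
Why: 1,4-Hydride reduction gives the C6=C10 enolate regiospecifically, a Zimmerman–Traxler aldol with acrolein on the face anti to the silyloxy group builds quaternary C10 with the C1 oxygen syn to C14 (the relative configuration step 7 needs), and O-acylation in the flask blocks retro-aldol; C1 and C10 are later erased, so only their relative configuration matters.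

Step 4
Reactants: 8 tert-butyl(diphenyl)(prop-2-yn-1-yloxy)silane; 9 vinylmagnesium bromide
Product: 12 tert-butyl{[(2E)-2-(iodomethylidene)but-3-en-1-yl]oxy}diphenylsilane (iodine cis to the vinyl group), via vinylcopper 10 (not isolated), via dienylcopper 11 (not isolated)
Conditions: 9, CuBr·SMe2, Et2O/Me2S, −45 °C; 8, −25 °C; I2, THF, −50 °C → rt
Reagents that add atoms: iodine (II)
Why: Normant syn-carbocupration puts vinyl on the internal and copper on the terminal alkyne carbon (the bulky silyl ether prevents chelation-reversed addition), and iodinolysis with retention fixes iodine cis to vinyl, which is the future C4=C5 geometry (C3 cis to C6).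

Step 5
Reactants: 7 tert-butyl (1S)-1-[(1S,4R)-4-{[tert-butyl(dimethyl)silyl]oxy}-1-methyl-2-oxocyclopentyl]prop-2-en-1-yl carbonate; 12 tert-butyl{[(2E)-2-(iodomethylidene)but-3-en-1-yl]oxy}diphenylsilane
Product: 15 tert-butyl (1S)-1-{(1S,4R)-4-[(tert-butyldimethylsilyl)oxy]-2-[(1E)-2-({[tert-butyl(diphenyl)silyl]oxy}methyl)buta-1,3-dien-1-yl]-2-hydroxy-1-methylcyclopentyl}prop-2-en-1-yl carbonate (dienyl on C6 cis to C14), via dienyllithium 13 (not isolated), via dienylcerium dichloride 14 (not isolated)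
Conditions: 12, t-BuLi (2 equiv), Et2O, −78 °C; CeCl3, THF, −78 °C; 7, −78 °C; AcOH quench at −78 °C
Reagents that add atoms: none
Why: Iodine–lithium exchange with retention, transmetalation to the weakly basic organocerium and 1,2-addition to the hindered, enolisable ketone from the face anti to the C1 side chain give the tertiary C6 carbinol, while the tert-butyl carbonate is inert at −78 °C.

Step 6
Reactants: 15 tert-butyl (1S)-1-{(1S,4R)-4-[(tert-butyldimethylsilyl)oxy]-2-[(1E)-2-({[tert-butyl(diphenyl)silyl]oxy}methyl)buta-1,3-dien-1-yl]-2-hydroxy-1-methylcyclopentyl}prop-2-en-1-yl carbonate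
Product: 16 trans-fused bicyclo[5.3.0]decadiene hydroxy carbonate (seven-membered ring C6(OH)–C5=C4(CH2OTBDPS)–C3=C2–C1(OCO2t-Bu)–C10(CH3); five-membered ring C6–C7–C8(OTBS)–C9–C10; C1–O and C6–O cis to each other and trans to C14)
Conditions: second-generation Grubbs catalyst RuCl2(=CHPh)(PCy3)(H2IMes) (5 mol %), CH2Cl2 (5 mM), 40 °C
Reagents that add atoms: none
Why: Ring-closing metathesis of the two monosubstituted alkenes closes the seven-membered ring, in which the new C2=C3 bond can only be cis and the diene is locked cis,cis; the trisubstituted C4=C5 bond does not compete.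

Step 7
Reactants: 16 trans-fused bicyclo[5.3.0]decadiene hydroxy carbonate
Product: 17 (2E,4Z,6E,9R)-9-[(tert-butyldimethylsilyl)oxy]-3-{[(tert-butyldiphenylsilyl)oxy]methyl}-7-methylcyclodeca-2,4,6-trien-1-one (germacrane labels: C6 ketone, 1(10)E, 2Z, C3 cis to C6 across C4=C5)
Conditions: Pd2(dba)3·CHCl3 (2.5 mol %), PPh3 (12 mol %), THF, 0 → 20 °C; product kept cold and used at once
Reagents that add atoms: none
Why: Proposed new method: zerovalent palladium ionises the allylic tert-butyl carbonate with inversion to a cycloheptadienyl-palladium cation, the carbonate anion loses CO2 and the tert-butoxide formed deprotonates the tertiary C6 alcohol, and the alkoxide then expels the C6–C10 bond antiperiplanar to palladium (Grob-type fragmentation with palladium as leaving group) to give the C6 ketone, the C1=C10 alkene and zerovalent palladium, a five-to-ten-membered ring expansion; because the carbonate is trans to C14, the double inversion leaves C2 cis to C14 (E alkene), the two cis alkenes come unchanged from the seven-membered ring, and neither C6 nor C10 carries a hydrogen for simple elimination; the closest known reactions are the Wharton–Grob fragmentation of 1,3-diol monosulfonates and the palladium-catalysed decarboxylative fragmentation of 4-vinyl-1,3-dioxan-2-ones to dienyl carbonyl compounds, neither shown for a ring-embedded allyl unit or for expansion to a cyclodecatrienone.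

Step 8
Reactants: 17 (2E,4Z,6E,9R)-9-[(tert-butyldimethylsilyl)oxy]-3-{[(tert-butyldiphenylsilyl)oxy]methyl}-7-methylcyclodeca-2,4,6-trien-1-one
Product: 18 (1R,8R,10R)-8-[(tert-butyldimethylsilyl)oxy]-15-[(tert-butyldiphenylsilyl)oxy]-1,10-epoxygermacra-2Z,4-dien-6-one (C3 cis to C6 across C4=C5)
Conditions: D-fructose-derived Shi ketone (30 mol %), 2KHSO5·KHSO4·K2SO4, K2CO3, Bu4NHSO4, MeCN/(MeO)2CH2/aq. Na2B4O7 buffer, −5 → 0 °C
Reagents that add atoms: potassium peroxymonosulfate (OOS(=O)(=O)[O-].[K+])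
Why: Shi asymmetric epoxidation: the electrophilic dioxirane attacks only the electron-rich trisubstituted E alkene (the dienone alkenes are electron-poor and the cis alkene is a poor substrate), and the spiro transition state of the D-fructose-derived ketone delivers oxygen to the face that gives (1R,10R), as it does for other E-trisubstituted alkenes; working at 0 °C also outruns 6π-electrocyclisation of the triene.

Step 9
Reactants: 18 (1R,8R,10R)-8-[(tert-butyldimethylsilyl)oxy]-15-[(tert-butyldiphenylsilyl)oxy]-1,10-epoxygermacra-2Z,4-dien-6-one; 19 methyl iodoacetate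
Product: 21 methyl (1R,7R,8R,10R)-8-[(tert-butyldimethylsilyl)oxy]-15-[(tert-butyldiphenylsilyl)oxy]-1,10-epoxy-6-oxo-13-norgermacra-2Z,4-dien-12-oate (C7–CH2CO2Me), via lithium enolate 20 (not isolated)
Conditions: LiN(i-Pr)2, THF, −78 °C; 19, DMPU, −78 → −40 °C
Reagents that add atoms: none
Why: Kinetic deprotonation can only occur at C7, and SN2 alkylation of the enolate anti to the C8 silyloxy group (allylic 1,3-strain model: H8 in the enolate plane) sets C7 as in the target; −78 °C suppresses β-elimination of the silyloxy group.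

Step 10
Reactants: 21 methyl (1R,7R,8R,10R)-8-[(tert-butyldimethylsilyl)oxy]-15-[(tert-butyldiphenylsilyl)oxy]-1,10-epoxy-6-oxo-13-norgermacra-2Z,4-dien-12-oate
Product: 23 (1R,6R,7S,8R,10R)-8-[(tert-butyldimethylsilyl)oxy]-15-[(tert-butyldiphenylsilyl)oxy]-1,10-epoxy-13-norgermacra-2Z,4-dien-12,6-olide (trans-fused γ-lactone), via hydroxy ester 22 (not isolated)
Conditions: (R)-2-methyl-CBS-oxazaborolidine (0.3 equiv), catecholborane, toluene, −78 °C; then DBU (cat.), toluene, rt
Reagents that add atoms: none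
Why: Corey–Bakshi–Shibata 1,2-reduction is reagent-controlled (dienyl as the large group, C7 as the small one) and sets C6 as R, and the γ-hydroxy ester then closes by intramolecular transesterification to the trans-fused lactone.

Step 11
Reactants: 23 (1R,6R,7S,8R,10R)-8-[(tert-butyldimethylsilyl)oxy]-15-[(tert-butyldiphenylsilyl)oxy]-1,10-epoxy-13-norgermacra-2Z,4-dien-12,6-olide
Product: 26 (1R,6R,7S,8R,10R)-8-[(tert-butyldimethylsilyl)oxy]-15-[(tert-butyldiphenylsilyl)oxy]-1,10-epoxygermacra-2Z,4,11(13)-trien-12,6-olide, via Mannich base 24 (not isolated), via methiodide 25 (not isolated)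
Conditions: LiN(i-Pr)2, THF, −78 °C; [CH2=NMe2]I, −78 °C → rt; MeI, MeOH, rt; NaHCO3, CH2Cl2/H2O
Reagents that add atoms: dimethyl(methylidene)ammonium iodide (C=[N+](C)C.[I-])
Why: Mannich reaction of the lactone enolate at C11 followed by quaternisation and Hofmann-type elimination installs the exocyclic methylene; no stereocentre is involved.

Step 12
Reactants: 26 (1R,6R,7S,8R,10R)-8-[(tert-butyldimethylsilyl)oxy]-15-[(tert-butyldiphenylsilyl)oxy]-1,10-epoxygermacra-2Z,4,11(13)-trien-12,6-olide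
Product: 27 (1R,6R,7R,8R,10R)-15-[(tert-butyldiphenylsilyl)oxy]-1,10-epoxy-8-hydroxygermacra-2Z,4,11(13)-trien-12,6-olide
Conditions: HF·pyridine, pyridine, THF, 0 °C → rt
Reagents that add atoms: none
Why: Fluoride-mediated desilylation removes the secondary TBS ether far faster than the primary TBDPS ether, and the pyridine buffer protects the vinyl epoxide.

Step 13
Reactants: 28 4-methylfuran-2(5H)-one
Product: 30 (2Z)-4-acetoxy-3-methylbut-2-enoic acid, via lithium hydroxy enoate 29 (not isolated)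
Conditions: LiOH·H2O (1.0 equiv), THF/H2O, rt, evaporate to dryness; LiN(SiMe3)2 (1.05 equiv), THF, −78 °C; Ac2O (1.0 equiv), −78 → 0 °C; cold 1 M HCl
Reagents that add atoms: lithium hydroxide ([Li+].[OH-]); acetic anhydride (CC(=O)OC(C)=O)
Why: Saponification opens the butenolide with the Z geometry fixed by the ring, and in the alkoxide–carboxylate dianion the alkoxide is acetylated much faster than the carboxylate, so the hydroxyl is capped before any relactonisation.

Step 14
Reactants: 27 (1R,6R,7R,8R,10R)-15-[(tert-butyldiphenylsilyl)oxy]-1,10-epoxy-8-hydroxygermacra-2Z,4,11(13)-trien-12,6-olide; 30 (2Z)-4-acetoxy-3-methylbut-2-enoic acid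
Product: 32 (1R,6R,7R,8R,10R)-8-{[(2Z)-4-acetoxy-3-methylbut-2-enoyl]oxy}-15-[(tert-butyldiphenylsilyl)oxy]-1,10-epoxygermacra-2Z,4,11(13)-trien-12,6-olide, via mixed anhydride 31 (not isolated)
Conditions: 30, 2,4,6-Cl3C6H2COCl, Et3N, toluene, rt; 27, DMAP, toluene, 0 °C → rt
Reagents that add atoms: none
Why: Yamaguchi esterification acylates the hindered secondary C8 alcohol through the mixed anhydride with retention at C8, and the short low-temperature DMAP stage limits Z to E isomerisation of the enoate.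

Step 15
Reactants: 32 (1R,6R,7R,8R,10R)-8-{[(2Z)-4-acetoxy-3-methylbut-2-enoyl]oxy}-15-[(tert-butyldiphenylsilyl)oxy]-1,10-epoxygermacra-2Z,4,11(13)-trien-12,6-olide
Product: 33 CNP0292814.1, (1R,6R,7R,8R,10R)-8-{[(2Z)-4-acetoxy-3-methylbut-2-enoyl]oxy}-1,10-epoxy-15-hydroxygermacra-2Z,4,11(13)-trien-12,6-olide
Conditions: Bu4NF/AcOH (1:1), THF, 0 °C → rt
Reagents that add atoms: none
Why: Buffered fluoride desilylation frees the primary allylic alcohol while the acetate, the enoate, the α-methylene lactone and the vinyl epoxide are left intact.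

**Compound list**

1 | (S)-4-[(tert-butyldimethylsilyl)oxy]cyclopent-2-en-1-one | O=C1C=C[C@@H](O[Si](C)(C)C(C)(C)C)C1 | starting material
2 | (S)-4-[(tert-butyldimethylsilyl)oxy]-2-iodocyclopent-2-en-1-one | O=C1C(I)=C[C@@H](O[Si](C)(C)C(C)(C)C)C1 | intermediate
3 | (S)-4-[(tert-butyldimethylsilyl)oxy]-2-methylcyclopent-2-en-1-one | O=C1C(C)=C[C@@H](O[Si](C)(C)C(C)(C)C)C1 | intermediate
4 | acrolein | C=CC=O | starting material
5 | lithium 4-[(tert-butyldimethylsilyl)oxy]-2-methylcyclopent-1-en-1-olate (C6=C10 enolate, C8 unchanged) | [Li]OC1=C(C)C[C@@H](O[Si](C)(C)C(C)(C)C)C1 | intermediate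
6 | lithium (1S)-1-[(1S,4R)-4-{[tert-butyl(dimethyl)silyl]oxy}-1-methyl-2-oxocyclopentyl]prop-2-en-1-olate | O=C1[C@](C)([C@@H](O[Li])C=C)C[C@@H](O[Si](C)(C)C(C)(C)C)C1 | intermediate
7 | tert-butyl (1S)-1-[(1S,4R)-4-{[tert-butyl(dimethyl)silyl]oxy}-1-methyl-2-oxocyclopentyl]prop-2-en-1-yl carbonate (C14 cis to OTBS; C1–O syn to C14 in the C6–C10–C1–C2 zigzag) | O=C1[C@](C)([C@@H](OC(=O)OC(C)(C)C)C=C)C[C@@H](O[Si](C)(C)C(C)(C)C)C1 | intermediate
8 | tert-butyl(diphenyl)(prop-2-yn-1-yloxy)silane | C#CCO[Si](c1ccccc1)(c1ccccc1)C(C)(C)C | starting material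
9 | vinylmagnesium bromide | C=C[Mg]Br | starting material
10 | vinylcopper (MgBr2 complex) | C=C[Cu] | intermediate
11 | [(1E)-2-({[tert-butyl(diphenyl)silyl]oxy}methyl)buta-1,3-dien-1-yl]copper (Cu cis to vinyl) | [Cu]/C=C(\C=C)CO[Si](c1ccccc1)(c1ccccc1)C(C)(C)C | intermediate
12 | tert-butyl{[(2E)-2-(iodomethylidene)but-3-en-1-yl]oxy}diphenylsilane (I cis to vinyl) | I/C=C(\C=C)CO[Si](c1ccccc1)(c1ccccc1)C(C)(C)C | intermediate
13 | [(1E)-2-({[tert-butyl(diphenyl)silyl]oxy}methyl)buta-1,3-dien-1-yl]lithium | [Li]/C=C(\C=C)CO[Si](c1ccccc1)(c1ccccc1)C(C)(C)C | intermediate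
14 | [(1E)-2-({[tert-butyl(diphenyl)silyl]oxy}methyl)buta-1,3-dien-1-yl]cerium dichloride | Cl[Ce](Cl)/C=C(\C=C)CO[Si](c1ccccc1)(c1ccccc1)C(C)(C)C | intermediate
15 | tert-butyl (1S)-1-{(1S,4R)-4-[(tert-butyldimethylsilyl)oxy]-2-[(1E)-2-({[tert-butyl(diphenyl)silyl]oxy}methyl)buta-1,3-dien-1-yl]-2-hydroxy-1-methylcyclopentyl}prop-2-en-1-yl carbonate (dienyl cis to C14) | O[C@]1(/C=C(\C=C)CO[Si](c2ccccc2)(c2ccccc2)C(C)(C)C)[C@](C)([C@@H](OC(=O)OC(C)(C)C)C=C)C[C@@H](O[Si](C)(C)C(C)(C)C)C1 | intermediate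
16 | trans-fused bicyclo[5.3.0]decadiene hydroxy carbonate (C1–OCO2t-Bu and C6–OH cis, both trans to C14; C8–OTBS cis to C14) | O[C@]12/C=C(CO[Si](c3ccccc3)(c3ccccc3)C(C)(C)C)\C=C/[C@H](OC(=O)OC(C)(C)C)[C@]1(C)C[C@@H](O[Si](C)(C)C(C)(C)C)C2 | intermediate
17 | (2E,4Z,6E,9R)-9-[(tert-butyldimethylsilyl)oxy]-3-{[(tert-butyldiphenylsilyl)oxy]methyl}-7-methylcyclodeca-2,4,6-trien-1-one | O=C1/C=C(CO[Si](c2ccccc2)(c2ccccc2)C(C)(C)C)\C=C/C=C(C)/C[C@@H](O[Si](C)(C)C(C)(C)C)C1 | intermediate
18 | (1R,8R,10R)-8-[(tert-butyldimethylsilyl)oxy]-15-[(tert-butyldiphenylsilyl)oxy]-1,10-epoxygermacra-2Z,4-dien-6-one | O=C1/C=C(CO[Si](c2ccccc2)(c2ccccc2)C(C)(C)C)\C=C/[C@H]2O[C@]2(C)C[C@@H](O[Si](C)(C)C(C)(C)C)C1 | intermediate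
19 | methyl iodoacetate | COC(=O)CI | starting material
20 | lithium C6=C7 enolate of 18 (enolate geometry not defined) | [Li]OC=1/C=C(CO[Si](c2ccccc2)(c2ccccc2)C(C)(C)C)\C=C/[C@H]2O[C@]2(C)C[C@@H](O[Si](C)(C)C(C)(C)C)C=1 | intermediate
21 | methyl (1R,7R,8R,10R)-8-[(tert-butyldimethylsilyl)oxy]-15-[(tert-butyldiphenylsilyl)oxy]-1,10-epoxy-6-oxo-13-norgermacra-2Z,4-dien-12-oate | O=C1/C=C(CO[Si](c2ccccc2)(c2ccccc2)C(C)(C)C)\C=C/[C@H]2O[C@]2(C)C[C@@H](O[Si](C)(C)C(C)(C)C)[C@H]1CC(=O)OC | intermediate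
22 | methyl (1R,6R,7S,8R,10R)-8-[(tert-butyldimethylsilyl)oxy]-15-[(tert-butyldiphenylsilyl)oxy]-1,10-epoxy-6-hydroxy-13-norgermacra-2Z,4-dien-12-oate | O[C@@H]1/C=C(CO[Si](c2ccccc2)(c2ccccc2)C(C)(C)C)\C=C/[C@H]2O[C@]2(C)C[C@@H](O[Si](C)(C)C(C)(C)C)[C@H]1CC(=O)OC | intermediate
23 | (1R,6R,7S,8R,10R)-8-[(tert-butyldimethylsilyl)oxy]-15-[(tert-butyldiphenylsilyl)oxy]-1,10-epoxy-13-norgermacra-2Z,4-dien-12,6-olide | C1C(=O)O[C@@H]2/C=C(CO[Si](c3ccccc3)(c3ccccc3)C(C)(C)C)\C=C/[C@H]3O[C@]3(C)C[C@@H](O[Si](C)(C)C(C)(C)C)[C@@H]12 | intermediate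
24 | 13-(dimethylamino)-11,13-dihydro derivative of 26 (Mannich base, C11 epimers) | CN(C)CC1C(=O)O[C@@H]2/C=C(CO[Si](c3ccccc3)(c3ccccc3)C(C)(C)C)\C=C/[C@H]3O[C@]3(C)C[C@@H](O[Si](C)(C)C(C)(C)C)[C@@H]12 | intermediate
25 | trimethylammonium iodide of 24 (C11 epimers) | C[N+](C)(C)CC1C(=O)O[C@@H]2/C=C(CO[Si](c3ccccc3)(c3ccccc3)C(C)(C)C)\C=C/[C@H]3O[C@]3(C)C[C@@H](O[Si](C)(C)C(C)(C)C)[C@@H]12.[I-] | intermediate
26 | (1R,6R,7S,8R,10R)-8-[(tert-butyldimethylsilyl)oxy]-15-[(tert-butyldiphenylsilyl)oxy]-1,10-epoxygermacra-2Z,4,11(13)-trien-12,6-olide | C=C1C(=O)O[C@@H]2/C=C(CO[Si](c3ccccc3)(c3ccccc3)C(C)(C)C)\C=C/[C@H]3O[C@]3(C)C[C@@H](O[Si](C)(C)C(C)(C)C)[C@@H]12 | intermediate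
27 | (1R,6R,7R,8R,10R)-15-[(tert-butyldiphenylsilyl)oxy]-1,10-epoxy-8-hydroxygermacra-2Z,4,11(13)-trien-12,6-olide | C=C1C(=O)O[C@@H]2/C=C(CO[Si](c3ccccc3)(c3ccccc3)C(C)(C)C)\C=C/[C@H]3O[C@]3(C)C[C@@H](O)[C@@H]12 | intermediate
28 | 4-methylfuran-2(5H)-one | CC1=CC(=O)OC1 | starting material
29 | lithium (2Z)-4-hydroxy-3-methylbut-2-enoate | [Li+].[O-]C(=O)/C=C(/C)CO | intermediate
30 | (2Z)-4-acetoxy-3-methylbut-2-enoic acid | OC(=O)/C=C(/C)COC(C)=O | intermediate
31 | (2Z)-4-acetoxy-3-methylbut-2-enoic 2,4,6-trichlorobenzoic anhydride | O=C(OC(=O)/C=C(/C)COC(C)=O)c1c(Cl)cc(Cl)cc1Cl | intermediate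
32 | (1R,6R,7R,8R,10R)-8-{[(2Z)-4-acetoxy-3-methylbut-2-enoyl]oxy}-15-[(tert-butyldiphenylsilyl)oxy]-1,10-epoxygermacra-2Z,4,11(13)-trien-12,6-olide | C=C1C(=O)O[C@@H]2/C=C(CO[Si](c3ccccc3)(c3ccccc3)C(C)(C)C)\C=C/[C@H]3O[C@]3(C)C[C@@H](OC(=O)/C=C(/C)COC(C)=O)[C@@H]12 | intermediate
33 | CNP0292814.1, (1R,6R,7R,8R,10R)-8-{[(2Z)-4-acetoxy-3-methylbut-2-enoyl]oxy}-1,10-epoxy-15-hydroxygermacra-2Z,4,11(13)-trien-12,6-olide (C3 cis to C6 across C4=C5) | C=C1C(=O)O[C@@H]2/C=C(CO)\C=C/[C@H]3O[C@]3(C)C[C@@H](OC(=O)/C=C(/C)COC(C)=O)[C@@H]12 | target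

**Step count**

Total: 15 steps. Longest linear sequence: 13 steps (1, 2, 3, 5, 6, 7, 8, 9, 10, 11, 12, 14, 15).

**Steps most likely to fail**

Step 7 (the new palladium-triggered ring expansion). The C6 alkoxide may instead attack the allyl terminus C3 and form an oxygen-bridged ether, or an inner-sphere (syn) fragmentation may give the 1(10)Z isomer. The fallback uses only known chemistry, sets out from 16 and returns at 17. The carbonate is cleaved reductively with i-Bu2AlH (CH2Cl2, −78 °C) to the free diol F1. MnO2 oxidises the secondary allylic alcohol to the C1 enone F2. NaBH4/CeCl3·7H2O (MeOH, −78 °C) delivers hydride anti to the angular C14 methyl and gives the C1-epimeric diol F3, with the C1 hydroxyl cis to C14 and trans to the C6 hydroxyl. Selective mesylation of the secondary alcohol (MsCl, Et3N, −30 °C) gives the C1-epimeric mesylate F4. KOt-Bu (THF, −78 → 0 °C) then effects the classical anionic Wharton–Grob fragmentation, mesylate antiperiplanar to C6–C10, to the same E trienone 17. The C1 inversion is needed because the classical fragmentation is anti, whereas the palladium version is net syn.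

Step 8 (epoxidation of the labile trienone). Trienone 17 can undergo 6π-electrocyclisation on warming, and the substrate may bias oxygen transfer to the wrong face of the macrocyclic E alkene. The fallback sets out from 17 and returns at 18. NBS in THF/H2O (−10 °C) forms the bromohydrin F5 (Br on C1, OH on tertiary C10), and K2CO3 in MeOH closes it to 18 with inversion at C1. Oxygen therefore ends on the face opposite to the one attacked by the electrophile, which makes this sequence the complement of any direct oxygen transfer that prefers the wrong face.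

Step 10 (C6 configuration and lactone fusion). The C7 stereocentre may override the catalyst and give the 6-epimer. The fallback sets out from 21 and returns at 23. The ketone is reduced from the substrate-preferred face (NaBH4/CeCl3·7H2O, or the enantiomeric catalyst) and the product closes to the 6-epimeric cis-fused lactone F6. LiOH (THF/H2O), then careful acidification to pH 5, gives the 6-epimeric hydroxy acid F7. Mitsunobu lactonisation (PPh3, DIAD, THF, 0 °C) then inverts C6 and gives the trans-fused lactone 23.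

**Further compounds**

F1 | step 7 | diol from 16 (C1–OH and C6–OH cis, both trans to C14) | O[C@]12/C=C(CO[Si](c3ccccc3)(c3ccccc3)C(C)(C)C)\C=C/[C@H](O)[C@]1(C)C[C@@H](O[Si](C)(C)C(C)(C)C)C2
F2 | step 7 | C1 enone (tertiary C6–OH retained) | O[C@]12/C=C(CO[Si](c3ccccc3)(c3ccccc3)C(C)(C)C)\C=C/C(=O)[C@]1(C)C[C@@H](O[Si](C)(C)C(C)(C)C)C2
F3 | step 7 | C1-epimeric diol (C1–OH cis to C14) | O[C@]12/C=C(CO[Si](c3ccccc3)(c3ccccc3)C(C)(C)C)\C=C/[C@@H](O)[C@]1(C)C[C@@H](O[Si](C)(C)C(C)(C)C)C2
F4 | step 7 | C1-epimeric mesylate | O[C@]12/C=C(CO[Si](c3ccccc3)(c3ccccc3)C(C)(C)C)\C=C/[C@@H](OS(C)(=O)=O)[C@]1(C)C[C@@H](O[Si](C)(C)C(C)(C)C)C2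
F5 | step 8 | bromohydrin (1-bromo-10-hydroxy) of 17 | O=C1/C=C(CO[Si](c2ccccc2)(c2ccccc2)C(C)(C)C)\C=C/[C@H](Br)[C@](C)(O)C[C@@H](O[Si](C)(C)C(C)(C)C)C1
F6 | step 10 | 6-epimeric cis-fused lactone | C1C(=O)O[C@H]2/C=C(CO[Si](c3ccccc3)(c3ccccc3)C(C)(C)C)\C=C/[C@H]3O[C@]3(C)C[C@@H](O[Si](C)(C)C(C)(C)C)[C@@H]12
F7 | step 10 | 6-epimeric hydroxy acid | O[C@H]1/C=C(CO[Si](c2ccccc2)(c2ccccc2)C(C)(C)C)\C=C/[C@H]2O[C@]2(C)C[C@@H](O[Si](C)(C)C(C)(C)C)[C@H]1CC(=O)O
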